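The data were generated by integration with constants of no real substance; scatter was added.

Monday's flask makes more target between 44 s and 66 s, namely 0.0225 M, than the 0.0133 M of its first 22 s, though its starting material and partner have fallen by then. So in Monday's flask the rate climbs with something that the run builds up.

| flask | starting material | partner | free catalyst | time |
|---|---|---|---|---|
| Monday's | 0.120 M | 0.360 M | 2.40 × 10⁻⁴ M |  |
| Tuesday's | 0.0720 M | 0.312 M | 2.40 × 10⁻⁴ M |  |
| Sunday's | 0.120 M | 0.360 M | 4.80 × 10⁻⁴ M |  |
| Saturday's | 0.480 M | 0.360 M | 2.40 × 10⁻⁴ M | 110 s |

- Monday's run (time / s: [target] / M): 22: 0.0133; 44: 0.0330; 66: 0.0555; 88: 0.0758; 110: 0.0912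
- Tuesday's run (time / s: [target] / M): 22: 0.0066; 44: 0.0134; 66: 0.0219; 88: 0.0297; 110: 0.0371
- Sunday's run (time / s: [target] / M): 22: 0.0234; 44: 0.0475; 66: 0.0708; 88: 0.0880; 110: 0.0999

(each reading ± 4 × 10⁻⁴ M)

- apparent order in [free catalyst] of the starting rate, round the charge of the Monday's run (the rate where two percent of its starting material have turned into target)
- the Tuesday's run starts with 0.0480 M less of starting material and of partner than the Monday's run, and with no target. Compared where both hold the same amount of starting material, once fifteen percent of what the Tuesday's run was charged with has turned into target, is the Tuesday's run faster, slower or alike (within a tenth)?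
- target in the Saturday's run at 110 s, as a share of the starting material charged

- Overall: starting material + partner -> target, with free catalyst as catalyst.
- Constant volume, constant temperature.
- Readings of a species count what is bound in complexes too.
- "The second partner" is partner.
- An order is taken over about fifteen percent of the charge, up and down.

In Monday's flask I divide the rate by starting material times partner, both taken at the middle of an interval. That quotient reads 0.0151 M⁻¹ s⁻¹ over the first interval and 0.0428 M⁻¹ s⁻¹ between 44 s and 66 s. It climbs with target, so I read target as opening a route of its own: autocatalysis. The line through these readings has slope 0.736 M⁻² s⁻¹. It gives 0.0139 M as the crossover amount, the target at which the target route matches the catalyst route.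

Now I turn each question round. A catalyst order of one needs target far below the crossover. At the point asked, Monday's flask holds 2.40 mM, so the catalyst's share of the rate, which is the order, comes to 0.853.

"Alike" needs equal target routes. At the compared point both flasks hold the same starting material and partner, but Tuesday's flask holds 0.0108 M of target and Monday's 0.0588 M. My rate ratio is 0.340, so Tuesday's flask is slower.

Saturday's flask could stop far below its ceiling if target stayed under the crossover for most of the run. Its catalyst route makes 1.76 mM s⁻¹, which reaches the crossover in 7.87 s, far less than 110 s. So I expect a share just under 75.0%, with partner the limiting reagent.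

The forecast gives 0.86 (0.75 to 0.95), slower, and 73% (62% to 75%). Its ground: “Monday's rate rises before it falls, so target speeds up the reaction.”

The flask gives 0.85, slower, and 74.1%.

    free catalyst + starting material ⇌ catalyst-substrate complex (20.70 M⁻¹ s⁻¹, 12.10 s⁻¹)
    catalyst-substrate complex + partner → target + free catalyst (339.0 M⁻¹ s⁻¹)
    2 free catalyst → 2 spent catalyst (40.60 M⁻¹ s⁻¹)
    starting material + partner + target → 2 target (0.8100 M⁻² s⁻¹)

Saturday's run proves the reason: with the step in which target makes more target it reaches 74.1%, and without that step 22.6%. Carried to Sunday's run, the doubled free catalyst doubles the crossover to 0.0278 M, and at 2.40 mM of target that gives a rate ratio of 1.85 over Monday's run, where the simulated ratio is 1.8. Saturday's flask also loses free catalyst to spent catalyst, yet its share is 74.1% with that loss and 74.5% without it.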